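The readings are simulated for substances that don't exist, and the scatter is random.

Begin with the constants that the earlier flasks can yield, a rate constant k and a decay constant λ, and turn each reading of product P into them.

| flask | starting material | partner | time |
|---|---|---|---|
| alder | 0.600 M | 0.900 M |  |
| birch | 1.20 M | 0.900 M |  |
| cedar | 0.600 M | 1.80 M |  |
| oak | 2.10 M | 0.900 M | 8.6 min |

- alder run (time / min: [product] / M): 1.2: 0.205; 2.5: 0.276; 3.7: 0.301; 4.9: 0.320; 6.1: 0.325; 7.4: 0.326; 8.6: 0.330
- birch run (time / min: [product] / M): 1.2: 0.375; 2.5: 0.470; 3.7: 0.508; 4.9: 0.524; 6.1: 0.539; 7.4: 0.550; 8.6: 0.552
- cedar run (time / min: [product] / M): 1.2: 0.313; 2.5: 0.373; 3.7: 0.395; 4.9: 0.406; 6.1: 0.419; 7.4: 0.418; 8.6: 0.425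

(scatter of a reading: 0.003 M)

- Overall: starting material + partner -> product.
- Constant volume, constant temperature.
- "The second partner" is partner.
- An order is taken over about fifteen percent of the charge, up and down.

1. the exponent of [starting material] in the starting rate at the charge of the alder run (at the point where two percent of the starting material have become product) (one fixed amount of product, the same in the runs compared)
2. the exponent of [partner] in the starting rate at the charge of the alder run (at the point where two percent of the starting material have become product)
3. product in the oak run at 8.6 min, as a share of the starting material charged

Work with the fractions left: with charges s of starting material and r of partner, f_S is one minus P/s and f_R is one minus P/r. Write the rate as k g s r f_S f_R, where g, beginning at one, is the slowing these fractions do not account for; integrating gives the dose D = ln(f_R/f_S)/(r − s), the time integral of k g, obtained from a single reading.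

At the first reading the dose is 0.532 /M in the alder run and 0.548 /M in the birch run, and at the last 1.14 /M and 1.11 /M, so take the order in starting material as one. The cedar run, with twice the partner, ends at 0.802 /M, less than the alder run, and its first reading gives 0.455 /M, a larger share of its last dose than in the alder run; so read g as falling sooner in the cedar run, and take the partner's order as near one as well.

Now lay g = exp(−λt) through the first and last alder doses: λ is 0.524 /min, k is 0.597 /M/min, and the starting rate of the alder run is 0.322 M/min. At 8.6 min in the alder run, the product of the fractions stands at 0.285, but this g stands at 0.0110, lower still, so on this reckoning the accumulated slowing sets the end. Carry the plateau dose, the mean of the alder and birch doses at the last reading, 1.13 /M, to the oak run, where partner is the limiting reagent. Solving the dose equation gives 0.259 for f_R/f_S, hence 0.750 M of product, or 35.7 % of the starting material.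

The forecast commits to 1, 0.95 and 35.7 %, adding that “excess partner seems to hasten the deactivation”.

The oak run gives 33.8 %; at the charge of the alder run the orders are 1.0 and 1.0.

    starting material + partner → product + by-product (0.6720 /M/min)
    2 partner → lost reagent (0.3438 /M/min)
    starting material → decomposed substrate (0.1734 /min)

The loss of starting material to decomposed substrate moves that share by less than one percentage point. Put the share back through the dose: the oak run received 0.952 /M, less than the 1.13 /M carried to it. Divided by the first rate constant above, the dose of the oak run equals 1.42 min of reaction at full strength within the 8.6 min asked.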